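The benzene ring is cut at C1'–C6' and C2'–C3', which leaves a methyl hept-2-ynoate carrying the finished C7–C9 stereotriad and a four-carbon silyloxydiene. The ring is lightly substituted (C9 on C1', an sp2 carbon on C2', methyl on C4', hydrogen on C3', C5' and C6'), so one Diels–Alder cycloaddition followed by loss of silanol closes and aromatizes the six-membered carbocycle with every substituent in place. In the precursor the C6 and C8 oxygens are kept as separate primary and secondary TBS ethers instead of being tied in one acetal, so that C6 can later be unmasked alone for building the 4-hydroxy-2-pyranone ring.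

Key step: step 10

Assumption: numbering follows the pyranone (O1, C2–C6), the side chain (C7–C9) and the benzene ring (C1'–C6'); sulfone 4 and the L-fructose-derived enantiomer of the Shi ketone are taken as purchasable.

Step 1
Reactants: 1 methyl (R)-3-hydroxy-2-methylpropanoate
Product: 2 methyl (R)-3-[(tert-butyldimethylsilyl)oxy]-2-methylpropanoate
Conditions: TBSCl, imidazole, CH2Cl2, 0 °C → rt
Reagents that add atoms: tert-butyldimethylsilyl chloride, CC(C)(C)[Si](C)(C)Cl
Why: Imidazole-promoted silylation of a primary alcohol is routine and leaves the C7 stereocenter, which comes from the starting material, untouched.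

Step 2
Reactants: 2 methyl (R)-3-[(tert-butyldimethylsilyl)oxy]-2-methylpropanoate
Product: 3 (R)-3-[(tert-butyldimethylsilyl)oxy]-2-methylpropanal
Conditions: i-Bu2AlH (1.1 equiv), CH2Cl2, −78 °C; aq. potassium sodium tartrate; crude product used at once
Reagents that add atoms: none
Why: Partial ester reduction with i-Bu2AlH at −78 °C stops at the aluminium hemiacetal, which releases the aldehyde only on neutral tartrate work-up, so the α-methyl stereocenter is not exposed to base.

Step 3
Reactants: 3 (R)-3-[(tert-butyldimethylsilyl)oxy]-2-methylpropanal; 4 5-(ethylsulfonyl)-1-phenyl-1H-tetrazole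
Product: 5 tert-butyldimethyl{[(2S,3E)-2-methylpent-3-en-1-yl]oxy}silane
Conditions: 4, KN(SiMe3)2, DME, −60 °C; then 3, −60 °C → rt
Reagents that add atoms: none
Why: Julia–Kocienski olefination, in which the potassium salt of the tetrazolyl sulfone adds to the aldehyde and the adduct collapses by Smiles rearrangement with loss of SO2 and tetrazolonate, a sequence that favours the (E)-alkene with a potassium counter-ion in DME.

Step 4
Reactants: 5 tert-butyldimethyl{[(2S,3E)-2-methylpent-3-en-1-yl]oxy}silane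
Product: 6 tert-butyldimethyl{(2R)-2-[(2S,3S)-3-methyloxiran-2-yl]propoxy}silane
Conditions: L-fructose-derived enantiomer of the Shi ketone (0.3 equiv), KHSO5 (Oxone), K2CO3, Bu4NHSO4, MeCN/CH2(OMe)2/aq. Na2B4O7 buffer, 0 °C
Reagents that add atoms: potassium peroxymonosulfate, [K+].[O-]S(=O)(=O)OO
Why: Shi asymmetric epoxidation, in which the dioxirane formed from the chiral ketone transfers oxygen through a spiro transition state; since the D-fructose-derived ketone gives R,R-epoxides from trans-alkenes, its enantiomer should set C8 and C9 as S,S under catalyst control.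

Step 5
Reactants: 6 tert-butyldimethyl{(2R)-2-[(2S,3S)-3-methyloxiran-2-yl]propoxy}silane; 7 ethynyltrimethylsilane
Product: 8 (2R,3R,4S)-1-[(tert-butyldimethylsilyl)oxy]-2,4-dimethyl-6-(trimethylsilyl)hex-5-yn-3-ol
Conditions: 7 (3 equiv), n-BuLi, THF, −78 °C; BF3·OEt2; then 6, −78 °C
Reagents that add atoms: none
Why: Yamaguchi–Hirao alkynylation, in which the BF3-activated epoxide is opened by SN2 attack of the alkynyllithium at the methyl-bearing C9 (less hindered than C8, which is flanked by the branched C7, and further from the electron-withdrawing C6 oxygen), so C9 is inverted to give the 8,9-syn relationship while C8 keeps its C–O bond and configuration.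

Step 6
Reactants: 8 (2R,3R,4S)-1-[(tert-butyldimethylsilyl)oxy]-2,4-dimethyl-6-(trimethylsilyl)hex-5-yn-3-ol
Product: 9 (3S,4R,5R)-4,6-bis[(tert-butyldimethylsilyl)oxy]-3,5-dimethyl-1-(trimethylsilyl)hex-1-yne
Conditions: TBSOTf, 2,6-lutidine, CH2Cl2, −78 → 0 °C
Reagents that add atoms: tert-butyldimethylsilyl trifluoromethanesulfonate, CC(C)(C)[Si](C)(C)OS(=O)(=O)C(F)(F)F
Why: Silylation with the silyl triflate and 2,6-lutidine is the standard way to protect a hindered secondary alcohol and gives the C8 ether a lability different from that of the primary C6 ether.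

Step 7
Reactants: 9 (3S,4R,5R)-4,6-bis[(tert-butyldimethylsilyl)oxy]-3,5-dimethyl-1-(trimethylsilyl)hex-1-yne
Product: 10 (3S,4R,5R)-4,6-bis[(tert-butyldimethylsilyl)oxy]-3,5-dimethylhex-1-yne
Conditions: K2CO3 (cat.), MeOH, rt
Reagents that add atoms: none
Why: Carbonate-catalysed methanolysis cleaves the C(sp)–SiMe3 bond selectively, since alkyl TBS ethers are inert to K2CO3 in methanol.

Step 8
Reactants: 10 (3S,4R,5R)-4,6-bis[(tert-butyldimethylsilyl)oxy]-3,5-dimethylhex-1-yne; 11 methyl chloroformate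
Product: 13 methyl (4S,5R,6R)-5,7-bis[(tert-butyldimethylsilyl)oxy]-4,6-dimethylhept-2-ynoate, via lithium acetylide 12 (not isolated)
Conditions: n-BuLi (1.05 equiv), THF, −78 °C; then 11, −78 → 0 °C
Reagents that add atoms: none
Why: Deprotonation of the terminal alkyne and C-acylation of the lithium acetylide with the chloroformate is a standard ynoate synthesis, and the propargylic C9–H is far too weakly acidic to be touched at −78 °C.

Step 9
Reactants: 14 (E)-2-methylbut-2-enal
Product: 15 (E)-2-methyl-1-[(trimethylsilyl)oxy]buta-1,3-diene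
Conditions: TMSCl, Et3N, ZnCl2 (cat.), toluene, 70 °C; distilled free of amine
Reagents that add atoms: trimethylsilyl chloride, C[Si](C)(C)Cl
Why: Silyl dienol ether formation, in which the enal is O-silylated under ZnCl2 catalysis and loses a γ-proton to Et3N, giving mainly the (E)-dienol ether, the isomer able to adopt the reactive s-cis geometry.

Step 10
Reactants: 13 methyl (4S,5R,6R)-5,7-bis[(tert-butyldimethylsilyl)oxy]-4,6-dimethylhept-2-ynoate; 15 (E)-2-methyl-1-[(trimethylsilyl)oxy]buta-1,3-diene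
Product: 17 methyl 2-{(2S,3R,4R)-3,5-bis[(tert-butyldimethylsilyl)oxy]-4-methylpentan-2-yl}-5-methylbenzoate, via cyclohexadiene cycloadduct 16 (not isolated)
Conditions: 15 (4 equiv), BHT (cat.), toluene, sealed tube, 150 °C; then PPTS (cat.), CH2Cl2, rt
Reagents that add atoms: none
Why: The thermal normal-demand Diels–Alder reaction between the electron-rich silyloxydiene and the electron-poor ynoate is concerted and closes the six-membered carbocycle in a single [4+2] event that forms C1'–C6' and C2'–C3' together. The closest known reaction type is the addition of 1-silyloxybutadienes to acetylenic esters followed by aromatizing loss of silanol. Cycloadduct 16 is a cyclohexa-1,4-diene with a doubly allylic C3'–OSiMe3 group and a C6' methylene, so mild acid triggers 1,4-elimination of Me3SiOH to the benzene ring. No stereocenter remains in the new ring, because the transient C3' center is destroyed on aromatization, and the propargylic C9 is not touched because the medium is neutral and the diene is amine-free. The only selectivity needed is regiochemical: the large HOMO coefficient at the diene terminus remote from oxygen pairs with the β-carbon of the ynoate, so the oxygen-bearing terminus joins the ester-bearing carbon and the methyl group lands on C4', the strong 1-oxygen donor overriding the weak opposite bias of the 2-methyl group. Only the (E)-dienol ether reaches the s-cis geometry, which is why the diene is used in excess.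

Step 11
Reactants: 17 methyl 2-{(2S,3R,4R)-3,5-bis[(tert-butyldimethylsilyl)oxy]-4-methylpentan-2-yl}-5-methylbenzoate
Product: 18 (2-{(2S,3R,4R)-3,5-bis[(tert-butyldimethylsilyl)oxy]-4-methylpentan-2-yl}-5-methylphenyl)methanol
Conditions: i-Bu2AlH (3 equiv), CH2Cl2, −78 → 0 °C; aq. potassium sodium tartrate
Reagents that add atoms: none
Why: Exhaustive hydride reduction of an aryl ester to the benzylic alcohol with excess i-Bu2AlH is routine and silyl ethers are inert to it.

Step 12
Reactants: 18 (2-{(2S,3R,4R)-3,5-bis[(tert-butyldimethylsilyl)oxy]-4-methylpentan-2-yl}-5-methylphenyl)methanol; 19 ethyl (triphenylphosphoranylidene)acetate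
Product: 21 ethyl (E)-3-(2-{(2S,3R,4R)-3,5-bis[(tert-butyldimethylsilyl)oxy]-4-methylpentan-2-yl}-5-methylphenyl)prop-2-enoate, via benzaldehyde 20 (not isolated)
Conditions: activated MnO2 (excess), 19 (1.3 equiv), CH2Cl2, reflux
Reagents that add atoms: none
Why: Tandem oxidation–Wittig olefination, in which MnO2 oxidizes only the benzylic alcohol and the stabilized ylide traps the aldehyde as it forms, giving the (E)-enoate as expected for a stabilized ylide.

Step 13
Reactants: 21 ethyl (E)-3-(2-{(2S,3R,4R)-3,5-bis[(tert-butyldimethylsilyl)oxy]-4-methylpentan-2-yl}-5-methylphenyl)prop-2-enoate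
Product: 22 (E)-3-(2-{(2S,3R,4R)-3,5-bis[(tert-butyldimethylsilyl)oxy]-4-methylpentan-2-yl}-5-methylphenyl)prop-2-en-1-ol
Conditions: i-Bu2AlH (2.5 equiv), CH2Cl2, −78 °C; aq. potassium sodium tartrate
Reagents that add atoms: none
Why: i-Bu2AlH reduces an α,β-unsaturated ester by 1,2-addition to the allylic alcohol at low temperature without touching the alkene or the silyl ethers.

Step 14
Reactants: 22 (E)-3-(2-{(2S,3R,4R)-3,5-bis[(tert-butyldimethylsilyl)oxy]-4-methylpentan-2-yl}-5-methylphenyl)prop-2-en-1-ol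
Product: 23 tert-butyl{[(E)-3-(2-{(2S,3R,4R)-3,5-bis[(tert-butyldimethylsilyl)oxy]-4-methylpentan-2-yl}-5-methylphenyl)prop-2-en-1-yl]oxy}diphenylsilane
Conditions: TBDPSCl, imidazole, CH2Cl2, rt
Reagents that add atoms: tert-butyldiphenylsilyl chloride, CC(C)(C)[Si](Cl)(c1ccccc1)c1ccccc1
Why: Silylation of the primary allylic alcohol, with the TBDPS group chosen because it withstands the acid that removes the primary TBS ether in the next step and still falls to fluoride at the end.

Step 15
Reactants: 23 tert-butyl{[(E)-3-(2-{(2S,3R,4R)-3,5-bis[(tert-butyldimethylsilyl)oxy]-4-methylpentan-2-yl}-5-methylphenyl)prop-2-en-1-yl]oxy}diphenylsilane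
Product: 24 (2R,3R,4S)-3-[(tert-butyldimethylsilyl)oxy]-4-{2-[(E)-3-[(tert-butyldiphenylsilyl)oxy]prop-1-en-1-yl]-4-methylphenyl}-2-methylpentan-1-ol
Conditions: camphorsulfonic acid (cat.), MeOH/CH2Cl2, 0 °C
Reagents that add atoms: none
Why: Acid-catalysed methanolysis of silyl ethers is governed by steric access, so the unhindered primary TBS ether at C6 should be cleaved well before the shielded secondary TBS ether at C8 and the bulkier TBDPS ether.

Step 16
Reactants: 24 (2R,3R,4S)-3-[(tert-butyldimethylsilyl)oxy]-4-{2-[(E)-3-[(tert-butyldiphenylsilyl)oxy]prop-1-en-1-yl]-4-methylphenyl}-2-methylpentan-1-ol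
Product: 25 (2S,3R,4S)-3-[(tert-butyldimethylsilyl)oxy]-4-{2-[(E)-3-[(tert-butyldiphenylsilyl)oxy]prop-1-en-1-yl]-4-methylphenyl}-2-methylpentanal
Conditions: Dess–Martin periodinane, NaHCO3, CH2Cl2, 0 °C → rt; used at once
Reagents that add atoms: none
Why: Dess–Martin oxidation under buffered, near-neutral conditions should give the α-branched aldehyde without epimerization at C7.

Step 17
Reactants: 25 (2S,3R,4S)-3-[(tert-butyldimethylsilyl)oxy]-4-{2-[(E)-3-[(tert-butyldiphenylsilyl)oxy]prop-1-en-1-yl]-4-methylphenyl}-2-methylpentanal; 26 ethyl 2-ethyl-3-oxobutanoate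
Product: 27 ethyl (6R,7R,8S)-7-[(tert-butyldimethylsilyl)oxy]-8-{2-[(E)-3-[(tert-butyldiphenylsilyl)oxy]prop-1-en-1-yl]-4-methylphenyl}-2-ethyl-5-hydroxy-6-methyl-3-oxononanoate (epimers at C2 and C5)
Conditions: 26 (2.5 equiv), NaH, THF, 0 °C; n-BuLi, 0 °C; then 25, −78 °C
Reagents that add atoms: none
Why: Aldol addition of the γ-carbon of the acetoacetate dianion to the aldehyde at −78 °C is fast enough to outrun enolization at C7, and the new carbinol center and the keto ester α-carbon need no control because both become sp2 carbons.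

Step 18
Reactants: 27 ethyl (6R,7R,8S)-7-[(tert-butyldimethylsilyl)oxy]-8-{2-[(E)-3-[(tert-butyldiphenylsilyl)oxy]prop-1-en-1-yl]-4-methylphenyl}-2-ethyl-5-hydroxy-6-methyl-3-oxononanoate
Product: 28 ethyl (6S,7R,8S)-7-[(tert-butyldimethylsilyl)oxy]-8-{2-[(E)-3-[(tert-butyldiphenylsilyl)oxy]prop-1-en-1-yl]-4-methylphenyl}-2-ethyl-6-methyl-3,5-dioxononanoate (epimers at C2)
Conditions: Dess–Martin periodinane, NaHCO3, CH2Cl2, rt
Reagents that add atoms: none
Why: Dess–Martin oxidation of a β-hydroxy ketone to the β-diketone is standard and the product is stabilized as its enol.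

Step 19
Reactants: 28 ethyl (6S,7R,8S)-7-[(tert-butyldimethylsilyl)oxy]-8-{2-[(E)-3-[(tert-butyldiphenylsilyl)oxy]prop-1-en-1-yl]-4-methylphenyl}-2-ethyl-6-methyl-3,5-dioxononanoate
Product: 29 6-[(2S,3R,4S)-3-[(tert-butyldimethylsilyl)oxy]-4-{2-[(E)-3-[(tert-butyldiphenylsilyl)oxy]prop-1-en-1-yl]-4-methylphenyl}pentan-2-yl]-3-ethyl-4-hydroxy-2H-pyran-2-one
Conditions: DBU, toluene, rt → 60 °C; dilute citric acid work-up
Reagents that add atoms: none
Why: Base-mediated lactonization of a 3,5-dioxo ester, in which the enol oxygen on C6 attacks the ester carbonyl in a 6-exo-trig acyl substitution and loss of ethanol gives the 4-hydroxy-2-pyranone, while enolization of the diketone toward C5 keeps C7 from being deprotonated.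

Step 20
Reactants: 29 6-[(2S,3R,4S)-3-[(tert-butyldimethylsilyl)oxy]-4-{2-[(E)-3-[(tert-butyldiphenylsilyl)oxy]prop-1-en-1-yl]-4-methylphenyl}pentan-2-yl]-3-ethyl-4-hydroxy-2H-pyran-2-one
Product: 30 Veramycin A, 3-ethyl-4-hydroxy-6-[(2S,3R,4S)-3-hydroxy-4-{2-[(E)-3-hydroxyprop-1-en-1-yl]-4-methylphenyl}pentan-2-yl]-2H-pyran-2-one
Conditions: Bu4NF (excess), THF, rt → 45 °C; aq. NH4Cl then dilute citric acid
Reagents that add atoms: none
Why: Fluoride-driven desilylation should remove the secondary TBS and the primary TBDPS ether in one operation, the pyranone persisting as its ammonium enolate until the mildly acidic work-up, and no stereocenter is touched.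

Compound list
1 | methyl (R)-3-hydroxy-2-methylpropanoate | OC[C@@H](C)C(=O)OC | starting material
2 | methyl (R)-3-[(tert-butyldimethylsilyl)oxy]-2-methylpropanoate | CC(C)(C)[Si](C)(C)OC[C@@H](C)C(=O)OC | intermediate
3 | (R)-3-[(tert-butyldimethylsilyl)oxy]-2-methylpropanal | CC(C)(C)[Si](C)(C)OC[C@@H](C)C=O | intermediate
4 | 5-(ethylsulfonyl)-1-phenyl-1H-tetrazole | CCS(=O)(=O)c1nnnn1-c1ccccc1 | starting material
5 | tert-butyldimethyl{[(2S,3E)-2-methylpent-3-en-1-yl]oxy}silane | CC(C)(C)[Si](C)(C)OC[C@@H](C)/C=C/C | intermediate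
6 | tert-butyldimethyl{(2R)-2-[(2S,3S)-3-methyloxiran-2-yl]propoxy}silane | CC(C)(C)[Si](C)(C)OC[C@@H](C)[C@@H]1O[C@H]1C | intermediate
7 | ethynyltrimethylsilane (trimethylsilylacetylene) | C#C[Si](C)(C)C | starting material
8 | (2R,3R,4S)-1-[(tert-butyldimethylsilyl)oxy]-2,4-dimethyl-6-(trimethylsilyl)hex-5-yn-3-ol | CC(C)(C)[Si](C)(C)OC[C@@H](C)[C@H](O)[C@@H](C)C#C[Si](C)(C)C | intermediate
9 | (3S,4R,5R)-4,6-bis[(tert-butyldimethylsilyl)oxy]-3,5-dimethyl-1-(trimethylsilyl)hex-1-yne | CC(C)(C)[Si](C)(C)OC[C@@H](C)[C@H](O[Si](C)(C)C(C)(C)C)[C@@H](C)C#C[Si](C)(C)C | intermediate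
10 | (3S,4R,5R)-4,6-bis[(tert-butyldimethylsilyl)oxy]-3,5-dimethylhex-1-yne | CC(C)(C)[Si](C)(C)OC[C@@H](C)[C@H](O[Si](C)(C)C(C)(C)C)[C@@H](C)C#C | intermediate
11 | methyl chloroformate | COC(=O)Cl | starting material
12 | lithium acetylide of 10 (formed in the flask) | CC(C)(C)[Si](C)(C)OC[C@@H](C)[C@H](O[Si](C)(C)C(C)(C)C)[C@@H](C)C#C[Li] | intermediate
13 | methyl (4S,5R,6R)-5,7-bis[(tert-butyldimethylsilyl)oxy]-4,6-dimethylhept-2-ynoate | CC(C)(C)[Si](C)(C)OC[C@@H](C)[C@H](O[Si](C)(C)C(C)(C)C)[C@@H](C)C#CC(=O)OC | intermediate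
14 | (E)-2-methylbut-2-enal | C/C=C(\C)C=O | starting material
15 | (E)-2-methyl-1-[(trimethylsilyl)oxy]buta-1,3-diene | C=C/C(C)=C/O[Si](C)(C)C | intermediate
16 | methyl 2-{(2S,3R,4R)-3,5-bis[(tert-butyldimethylsilyl)oxy]-4-methylpentan-2-yl}-5-methyl-6-[(trimethylsilyl)oxy]cyclohexa-1,4-diene-1-carboxylate (C6 epimers, formed in the flask) | CC(C)(C)[Si](C)(C)OC[C@@H](C)[C@H](O[Si](C)(C)C(C)(C)C)[C@@H](C)C1=C(C(=O)OC)C(O[Si](C)(C)C)C(C)=CC1 | intermediate
17 | methyl 2-{(2S,3R,4R)-3,5-bis[(tert-butyldimethylsilyl)oxy]-4-methylpentan-2-yl}-5-methylbenzoate | CC(C)(C)[Si](C)(C)OC[C@@H](C)[C@H](O[Si](C)(C)C(C)(C)C)[C@@H](C)c1ccc(C)cc1C(=O)OC | intermediate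
18 | (2-{(2S,3R,4R)-3,5-bis[(tert-butyldimethylsilyl)oxy]-4-methylpentan-2-yl}-5-methylphenyl)methanol | CC(C)(C)[Si](C)(C)OC[C@@H](C)[C@H](O[Si](C)(C)C(C)(C)C)[C@@H](C)c1ccc(C)cc1CO | intermediate
19 | ethyl (triphenylphosphoranylidene)acetate | CCOC(=O)C=P(c1ccccc1)(c1ccccc1)c1ccccc1 | starting material
20 | 2-{(2S,3R,4R)-3,5-bis[(tert-butyldimethylsilyl)oxy]-4-methylpentan-2-yl}-5-methylbenzaldehyde (formed in the flask) | CC(C)(C)[Si](C)(C)OC[C@@H](C)[C@H](O[Si](C)(C)C(C)(C)C)[C@@H](C)c1ccc(C)cc1C=O | intermediate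
21 | ethyl (E)-3-(2-{(2S,3R,4R)-3,5-bis[(tert-butyldimethylsilyl)oxy]-4-methylpentan-2-yl}-5-methylphenyl)prop-2-enoate | CC(C)(C)[Si](C)(C)OC[C@@H](C)[C@H](O[Si](C)(C)C(C)(C)C)[C@@H](C)c1ccc(C)cc1/C=C/C(=O)OCC | intermediate
22 | (E)-3-(2-{(2S,3R,4R)-3,5-bis[(tert-butyldimethylsilyl)oxy]-4-methylpentan-2-yl}-5-methylphenyl)prop-2-en-1-ol | CC(C)(C)[Si](C)(C)OC[C@@H](C)[C@H](O[Si](C)(C)C(C)(C)C)[C@@H](C)c1ccc(C)cc1/C=C/CO | intermediate
23 | tert-butyl{[(E)-3-(2-{(2S,3R,4R)-3,5-bis[(tert-butyldimethylsilyl)oxy]-4-methylpentan-2-yl}-5-methylphenyl)prop-2-en-1-yl]oxy}diphenylsilane | CC(C)(C)[Si](C)(C)OC[C@@H](C)[C@H](O[Si](C)(C)C(C)(C)C)[C@@H](C)c1ccc(C)cc1/C=C/CO[Si](c1ccccc1)(c1ccccc1)C(C)(C)C | intermediate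
24 | (2R,3R,4S)-3-[(tert-butyldimethylsilyl)oxy]-4-{2-[(E)-3-[(tert-butyldiphenylsilyl)oxy]prop-1-en-1-yl]-4-methylphenyl}-2-methylpentan-1-ol | OC[C@@H](C)[C@H](O[Si](C)(C)C(C)(C)C)[C@@H](C)c1ccc(C)cc1/C=C/CO[Si](c1ccccc1)(c1ccccc1)C(C)(C)C | intermediate
25 | (2S,3R,4S)-3-[(tert-butyldimethylsilyl)oxy]-4-{2-[(E)-3-[(tert-butyldiphenylsilyl)oxy]prop-1-en-1-yl]-4-methylphenyl}-2-methylpentanal | O=C[C@@H](C)[C@H](O[Si](C)(C)C(C)(C)C)[C@@H](C)c1ccc(C)cc1/C=C/CO[Si](c1ccccc1)(c1ccccc1)C(C)(C)C | intermediate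
26 | ethyl 2-ethyl-3-oxobutanoate | CCOC(=O)C(CC)C(C)=O | starting material
27 | ethyl (6R,7R,8S)-7-[(tert-butyldimethylsilyl)oxy]-8-{2-[(E)-3-[(tert-butyldiphenylsilyl)oxy]prop-1-en-1-yl]-4-methylphenyl}-2-ethyl-5-hydroxy-6-methyl-3-oxononanoate (epimers at C2 and C5) | CCOC(=O)C(CC)C(=O)CC(O)[C@@H](C)[C@H](O[Si](C)(C)C(C)(C)C)[C@@H](C)c1ccc(C)cc1/C=C/CO[Si](c1ccccc1)(c1ccccc1)C(C)(C)C | intermediate
28 | ethyl (6S,7R,8S)-7-[(tert-butyldimethylsilyl)oxy]-8-{2-[(E)-3-[(tert-butyldiphenylsilyl)oxy]prop-1-en-1-yl]-4-methylphenyl}-2-ethyl-6-methyl-3,5-dioxononanoate (epimers at C2) | CCOC(=O)C(CC)C(=O)CC(=O)[C@@H](C)[C@H](O[Si](C)(C)C(C)(C)C)[C@@H](C)c1ccc(C)cc1/C=C/CO[Si](c1ccccc1)(c1ccccc1)C(C)(C)C | intermediate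
29 | 6-[(2S,3R,4S)-3-[(tert-butyldimethylsilyl)oxy]-4-{2-[(E)-3-[(tert-butyldiphenylsilyl)oxy]prop-1-en-1-yl]-4-methylphenyl}pentan-2-yl]-3-ethyl-4-hydroxy-2H-pyran-2-one | CCc1c(O)cc([C@@H](C)[C@H](O[Si](C)(C)C(C)(C)C)[C@@H](C)c2ccc(C)cc2/C=C/CO[Si](c2ccccc2)(c2ccccc2)C(C)(C)C)oc1=O | intermediate
30 | Veramycin A, 3-ethyl-4-hydroxy-6-[(2S,3R,4S)-3-hydroxy-4-{2-[(E)-3-hydroxyprop-1-en-1-yl]-4-methylphenyl}pentan-2-yl]-2H-pyran-2-one | CCc1c(O)cc([C@@H](C)[C@H](O)[C@@H](C)c2ccc(C)cc2/C=C/CO)oc1=O | target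

Total step count: 20 (steps 1–8 and 10–20 on the main line, step 9 for the diene).
Longest linear sequence: 19 steps, from 1 to 30.

Steps most likely to fail

1. Step 10. Cycloaddition at the hindered, alkyl-substituted β-carbon of the ynoate may be slower than thermal oligomerization or hydrolysis of the diene. Traces of base could also isomerize the ynoate toward an allenoate and erode C9. The fallback gives up ring construction and brings in a preformed benzene ring; it sets out from epoxide 6 and comes back at benzylic alcohol 18. Commercial (2-bromo-5-methylphenyl)methanol is etherified (NaH, 4-methoxybenzyl chloride, DMF) to 1-bromo-2-{[(4-methoxybenzyl)oxy]methyl}-4-methylbenzene F1, and Mg in THF converts this into the arylmagnesium bromide F2. Copper-catalysed opening of 6 by F2 (CuI, 10 mol %, THF, −30 → 0 °C) should occur at C9 with inversion, under the same steric bias as step 5, to give the aryl-bearing stereotriad alcohol F3. Silylation of the C8 hydroxyl (TBSOTf, 2,6-lutidine) gives the bis-TBS ether F4, and oxidative removal of the 4-methoxybenzyl group (DDQ, CH2Cl2/pH 7 buffer) gives 18.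

2. Step 5. Regiocontrol may be lost through attack at C8, or the BF3-activated epoxide may rearrange or be captured internally by the C6 silyloxy oxygen before the acetylide arrives. The fallback replaces epoxide opening by a carbonyl addition that sets C8 and C9 together; it sets out from aldehyde 3 and comes back at alkyne 10. But-3-yn-2-ol of the appropriate hand is mesylated (MsCl, Et3N, CH2Cl2) to but-3-yn-2-yl methanesulfonate F5, and anti SN2' displacement with Bu3SnLi and CuBr·SMe2 gives tributyl(buta-1,2-dien-1-yl)stannane F6. Addition of the matched enantiomer of F6 to 3 promoted by BF3·OEt2 (CH2Cl2, −78 °C) runs through an open transition state with anti SE2' delivery and Felkin attack, two preferences that reinforce each other here, and should give the syn,syn homopropargylic alcohol (2R,3R,4S)-1-[(tert-butyldimethylsilyl)oxy]-2,4-dimethylhex-5-yn-3-ol F7 with the terminal alkyne already in place. Silylation (TBSOTf, 2,6-lutidine) then gives 10.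

3. Step 3. E-selectivity may be incomplete and the α-methyl aldehyde may epimerize under the basic conditions. The geometric isomers of this small, non-polar alkene would be hard to separate and would carry a C9 epimer forward. The fallback is a chromium-mediated gem-dimetallic olefination (Takai–Utimoto ethylidenation) under non-basic conditions; it sets out from aldehyde 3 and comes back at alkene 5. Treatment of 3 with CH3CHI2 and CrCl2 in THF at rt should give 5 directly with high E-selectivity and without exposure of C7 to base; no new compound arises.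

Further compounds
F1 | step 10 | 1-bromo-2-{[(4-methoxybenzyl)oxy]methyl}-4-methylbenzene | COc1ccc(COCc2cc(C)ccc2Br)cc1
F2 | step 10 | [2-({(4-methoxybenzyl)oxy}methyl)-4-methylphenyl]magnesium bromide | COc1ccc(COCc2cc(C)ccc2[Mg]Br)cc1
F3 | step 10 | (2R,3R,4S)-1-[(tert-butyldimethylsilyl)oxy]-4-[2-({(4-methoxybenzyl)oxy}methyl)-4-methylphenyl]-2-methylpentan-3-ol | CC(C)(C)[Si](C)(C)OC[C@@H](C)[C@H](O)[C@@H](C)c1ccc(C)cc1COCc1ccc(OC)cc1
F4 | step 10 | 1-{(2S,3R,4R)-3,5-bis[(tert-butyldimethylsilyl)oxy]-4-methylpentan-2-yl}-2-{[(4-methoxybenzyl)oxy]methyl}-4-methylbenzene | CC(C)(C)[Si](C)(C)OC[C@@H](C)[C@H](O[Si](C)(C)C(C)(C)C)[C@@H](C)c1ccc(C)cc1COCc1ccc(OC)cc1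
F5 | step 5 | but-3-yn-2-yl methanesulfonate | C#CC(C)OS(C)(=O)=O
F6 | step 5 | tributyl(buta-1,2-dien-1-yl)stannane (one enantiomer; the structures do not show the hand of F5 or F6) | CCCC[Sn](CCCC)(CCCC)[CH]=C=[CH]C
F7 | step 5 | (2R,3R,4S)-1-[(tert-butyldimethylsilyl)oxy]-2,4-dimethylhex-5-yn-3-ol | CC(C)(C)[Si](C)(C)OC[C@@H](C)[C@H](O)[C@@H](C)C#C
F0 | step 3 | none | none
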